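**Retrosynthetic overview**
1. Target 28 ⇐ triol 26 by one oxidation that makes the C14 enal and closes the γ-lactone (lactone ring formed last); 26 ⇐ bis-silyl ether 25.
2. 25 ⇐ bromo enal 23 by intramolecular Nozaki–Hiyama allylation (C6–C7). This one step closes the ten-membered ring (formed first) and sets C6 and C7 under control of C8; it replaces the usual "intermolecular allylation/lactone, then ring-closing metathesis" sequence.
3. 23 ⇐ 18 + 22 (cross-metathesis); 18 ⇐ alkylzinc from 16 + Z-iodoenal 4 (Negishi, C3–C4, fixes the C4=C5 geometry).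
4. 16 ⇐ E-alkylidene lactone 10 ⇐ phosphono lactone 9 + aldehyde 6 (Horner–Wadsworth–Emmons, fixes the C1=C10 geometry); 9 ⇐ (R)-2-ethenyloxirane 7 (source of C8) + 8; the acyl stereocentre is bought as acid 13.

Assumption: 1, 5, 7, 8, 13 and 19 are taken as commercial (7 as the R and 13 as the S enantiomer); atoms are labelled with germacrane numbering (C6 lactone CH–O, C7 ring-fusion CH, C8 CH–O-acyl, C11–C13 methylene-lactone unit, C14 formyl carbon, C15 acetoxymethyl carbon); TBS = tert-butyl(dimethyl)silyl, PMB = 4-methoxybenzyl.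

**Route**

Step 1
Reactants: 1 but-2-yne-1,4-diol
Product: 2 4-hydroxybut-2-yn-1-yl acetate
Conditions: Ac2O (0.35 equiv), pyridine, THF, 0 °C
Reagents that add atoms: acetic anhydride, CC(=O)OC(C)=O
Why: Nucleophilic acyl substitution on a symmetric diol used in threefold excess gives mainly the monoacetate, and this acetyl group becomes the C15 acetate of the target.

Step 2
Reactants: 2 4-hydroxybut-2-yn-1-yl acetate
Product: 3 4-acetoxybut-2-ynal
Conditions: MnO2 (15 equiv), CH2Cl2, rt
Reagents that add atoms: none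
Why: MnO2 oxidation is selective for the propargylic alcohol and stops at the ynal without touching the acetate.

Step 3
Reactants: 3 4-acetoxybut-2-ynal
Product: 4 (Z)-4-acetoxy-3-iodobut-2-enal
Conditions: NaI (1.5 equiv), AcOH, rt
Reagents that add atoms: sodium iodide, [Na+].[I-]
Why: Conjugate hydroiodination of the ynal (iodide adds at the β-carbon, the allenolate is protonated anti to iodine) gives the Z isomer with iodine cis to the formyl group, which fixes the later C4=C5 geometry.

Step 4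
Reactants: 5 3-[(4-methoxyphenyl)methoxy]propan-1-ol
Product: 6 3-[(4-methoxyphenyl)methoxy]propanal
Conditions: TEMPO (0.1 equiv), PhI(OAc)2 (1.1 equiv), CH2Cl2, rt
Reagents that add atoms: none
Why: Oxoammonium (TEMPO) oxidation takes the primary alcohol to the aldehyde without over-oxidation or loss of the PMB ether.

Step 5
Reactants: 7 (2R)-2-ethenyloxirane; 8 triethyl phosphonoacetate
Product: 9 diethyl [(5S)-5-ethenyl-2-oxooxolan-3-yl]phosphonate
Conditions: NaOEt (1.1 equiv), EtOH, 0 → 60 °C; AcOH quench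
Reagents that add atoms: none
Why: The phosphonoacetate anion opens the epoxide by SN2 attack at the unsubstituted CH2 and the alkoxide lactonises onto the ethyl ester, so the C–O stereocentre (future C8) is untouched and keeps its configuration (R becomes S only through CIP priorities).

Step 6
Reactants: 9 diethyl [(5S)-5-ethenyl-2-oxooxolan-3-yl]phosphonate; 6 3-[(4-methoxyphenyl)methoxy]propanal
Product: 10 (3E,5S)-5-ethenyl-3-{3-[(4-methoxyphenyl)methoxy]propylidene}oxolan-2-one
Conditions: KOtBu (1.0 equiv), THF, −78 → 0 °C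
Reagents that add atoms: none
Why: Horner–Wadsworth–Emmons olefination of the α-phosphono lactone gives the E-alkylidene lactone (chain anti to the lactone carbonyl), which is the C1=C10 geometry of the target.

Step 7
Reactants: 10 (3E,5S)-alkylidene lactone
Product: 11 (3S,5E)-5-(hydroxymethyl)-8-[(4-methoxyphenyl)methoxy]octa-1,5-dien-3-ol
Conditions: iBu2AlH (4 equiv), CH2Cl2, −78 → 0 °C; aq. potassium sodium tartrate
Reagents that add atoms: none
Why: Hydride 1,2-reduction of the unsaturated lactone through the lactol gives the 2-alkylidene-1,4-diol with the alkene geometry and C8 unchanged.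

Step 8
Reactants: 11 diol
Product: 12 (3S,5E)-5-[(TBS-oxy)methyl]-8-[(4-methoxyphenyl)methoxy]octa-1,5-dien-3-ol
Conditions: TBSCl (1.05 equiv), imidazole, CH2Cl2, −20 °C
Reagents that add atoms: tert-butyldimethylsilyl chloride, CC(C)(C)[Si](C)(C)Cl
Why: Silylation is selective for the primary allylic hydroxyl (C14–OH) over the secondary one on steric grounds.

Step 9
Reactants: 12 silyl ether alcohol; 13 (2S)-2-methylbutanoic acid
Product: 14 (3S,5E)-5-[(TBS-oxy)methyl]-8-[(4-methoxyphenyl)methoxy]octa-1,5-dien-3-yl (2S)-2-methylbutanoate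
Conditions: DCC, DMAP (0.1 equiv), CH2Cl2, 0 °C → rt
Reagents that add atoms: none
Why: Steglich esterification puts the (S)-2-methylbutanoate on O8 without touching either stereocentre.

Step 10
Reactants: 14 PMB ether ester
Product: 15 (3S,5E)-5-[(TBS-oxy)methyl]-8-hydroxyocta-1,5-dien-3-yl (2S)-2-methylbutanoate
Conditions: DDQ (1.2 equiv), CH2Cl2/pH 7 buffer, 0 °C
Reagents that add atoms: none
Why: Oxidative PMB cleavage (benzylic hydride abstraction, hydrolysis of the oxocarbenium ion) frees the primary alcohol while silyl ether, ester and alkenes survive.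

Step 11
Reactants: 15 primary alcohol
Product: 16 (3S,5E)-5-[(TBS-oxy)methyl]-8-iodoocta-1,5-dien-3-yl (2S)-2-methylbutanoate
Conditions: I2, PPh3, imidazole, CH2Cl2, 0 °C
Reagents that add atoms: iodine, I-I
Why: Appel-type (Garegg–Samuelsson) iodination is an SN2 displacement at the primary carbon through the alkoxyphosphonium ion.

Step 12
Reactants: 16 primary iodide; 4 (Z)-4-acetoxy-3-iodobut-2-enal
Product: 18 (3S,5E,9E)-9-(acetoxymethyl)-5-[(TBS-oxy)methyl]-11-oxoundeca-1,5,9-trien-3-yl (2S)-2-methylbutanoate, via alkylzinc iodide 17 (not isolated)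
Conditions: Zn dust, LiCl, THF, 40 °C; then 4, Pd(PPh3)4 (5 mol%), THF, rt
Reagents that add atoms: none
Why: Zinc insertion into the primary C–I bond followed by Negishi cross-coupling with the vinyl iodide (zerovalent palladium, retention of alkene geometry) puts C3 cis to the formyl group, and the alkylzinc tolerates the esters and the aldehyde.

Step 13
Reactants: 19 2-methylidenepropane-1,3-diol
Product: 20 2-[(TBS-oxy)methyl]prop-2-en-1-ol
Conditions: NaH (1.0 equiv), THF, 0 °C; then TBSCl (1.0 equiv)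
Reagents that add atoms: tert-butyldimethylsilyl chloride, CC(C)(C)[Si](C)(C)Cl
Why: Monosilylation of a symmetric diol through its sparingly soluble monosodium alkoxide gives the mono-ether cleanly.

Step 14
Reactants: 20 2-[(TBS-oxy)methyl]prop-2-en-1-ol
Product: 22 {[2-(bromomethyl)prop-2-en-1-yl]oxy}(tert-butyl)dimethylsilane, via allylic mesylate 21 (not isolated)
Conditions: MsCl, Et3N, CH2Cl2, −20 °C; then LiBr, THF, rt
Reagents that add atoms: lithium bromide, [Li+].[Br-]
Why: Mesylation followed by SN2 displacement with bromide gives the allylic bromide under non-acidic conditions that keep the silyl ether.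

Step 15
Reactants: 18 trienal ester; 22 allylic bromide
Product: 23 (4S,6E,10E)-10-(acetoxymethyl)-1-bromo-2,6-bis[(TBS-oxy)methyl]-12-oxododeca-2,6,10-trien-4-yl (2S)-2-methylbutanoate (2E/2Z mixture)
Conditions: 22 (5 equiv), second-generation Hoveyda–Grubbs catalyst (10 mol%), CH2Cl2, 40 °C
Reagents that add atoms: none
Why: Olefin cross-metathesis engages only the monosubstituted vinyl group of 18 with the 1,1-disubstituted partner used in excess (trisubstituted alkenes and the enal are spectators), and the E/Z mixture at the new bond is harmless because both isomers give the same allylchromium in step 16.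

Step 16
Reactants: 23 bromo enal
Product: 25 (1(10)E,4E,6R,7S,8S)-15-acetoxy-12,14-bis(TBS-oxy)-6-hydroxygermacra-1(10),4,11(13)-trien-8-yl (2S)-2-methylbutanoate, via allylchromium dichloride 24 (not isolated)
Conditions: CrCl2 (10 equiv), THF, rt, 2 mM, syringe-pump addition of 23; aq. NH4Cl
Reagents that add atoms: none
Why: Intramolecular Nozaki–Hiyama allylation, in which divalent chromium turns the allylic bromide into an equilibrating allylchromium (trivalent chromium) that adds through its γ-carbon C7 to the enal in a Zimmerman–Traxler chair, giving the 6,7-anti product (the trans-lactone precursor); at C7 the face is set by C8, whose hydrogen eclipses the alkene (A(1,3) strain) so that the acyloxy group lies anti to the forming bond (Felkin-type) and the tethered C9 sits on the attacking face.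

Step 17
Reactants: 25 macrocyclic bis-silyl ether
Product: 26 (1(10)E,4E,6R,7S,8S)-15-acetoxy-6,12,14-trihydroxygermacra-1(10),4,11(13)-trien-8-yl (2S)-2-methylbutanoate
Conditions: HF·pyridine, pyridine, THF, 0 °C → rt
Reagents that add atoms: none
Why: Buffered fluoride desilylation removes both primary TBS ethers without acyl migration or ester cleavage.

Step 18
Reactants: 26 triol
Product: 28 [(3aR,4S,6E,10E,11aR)-10-(acetoxymethyl)-6-formyl-3-methylidene-2-oxo-2,3,3a,4,5,8,9,11a-octahydrocyclodeca[b]furan-4-yl] (2S)-2-methylbutanoate, via lactol 27 (not isolated)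
Conditions: TEMPO (0.3 equiv), PhI(OAc)2 (3.5 equiv), CH2Cl2, rt
Reagents that add atoms: none
Why: TEMPO/PhI(OAc)2 oxidises the two primary allylic alcohols in preference to the secondary one, so C14 becomes the enal while the C12 aldehyde is trapped by the C6 hydroxyl as a lactol and oxidised on to the α-methylene-γ-lactone (oxidative lactonisation); no stereocentre is touched.

**Compound list**
1 | but-2-yne-1,4-diol | OCC#CCO | starting material
2 | 4-hydroxybut-2-yn-1-yl acetate | CC(=O)OCC#CCO | intermediate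
3 | 4-acetoxybut-2-ynal (4-oxobut-2-yn-1-yl acetate) | CC(=O)OCC#CC=O | intermediate
4 | (Z)-4-acetoxy-3-iodobut-2-enal (iodine cis to CHO) | O=C/C=C(/COC(C)=O)I | intermediate
5 | 3-[(4-methoxyphenyl)methoxy]propan-1-ol | COc1ccc(COCCCO)cc1 | starting material
6 | 3-[(4-methoxyphenyl)methoxy]propanal | COc1ccc(COCCC=O)cc1 | intermediate
7 | (2R)-2-ethenyloxirane | C=C[C@@H]1CO1 | starting material
8 | triethyl phosphonoacetate | CCOC(=O)CP(=O)(OCC)OCC | starting material
9 | diethyl [(5S)-5-ethenyl-2-oxooxolan-3-yl]phosphonate (both C3 epimers) | C=C[C@H]1OC(=O)C(P(=O)(OCC)OCC)C1 | intermediate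
10 | (3E,5S)-5-ethenyl-3-{3-[(4-methoxyphenyl)methoxy]propylidene}oxolan-2-one | C=C[C@@H]1C/C(=C\CCOCc2ccc(OC)cc2)C(=O)O1 | intermediate
11 | (3S,5E)-5-(hydroxymethyl)-8-[(4-methoxyphenyl)methoxy]octa-1,5-dien-3-ol | COc1ccc(COCC/C=C(/CO)C[C@H](O)C=C)cc1 | intermediate
12 | (3S,5E)-5-({[tert-butyl(dimethyl)silyl]oxy}methyl)-8-[(4-methoxyphenyl)methoxy]octa-1,5-dien-3-ol | COc1ccc(COCC/C=C(/CO[Si](C)(C)C(C)(C)C)C[C@H](O)C=C)cc1 | intermediate
13 | (2S)-2-methylbutanoic acid | CC[C@H](C)C(=O)O | starting material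
14 | (3S,5E)-5-({[tert-butyl(dimethyl)silyl]oxy}methyl)-8-[(4-methoxyphenyl)methoxy]octa-1,5-dien-3-yl (2S)-2-methylbutanoate | COc1ccc(COCC/C=C(/CO[Si](C)(C)C(C)(C)C)C[C@H](OC(=O)[C@@H](C)CC)C=C)cc1 | intermediate
15 | (3S,5E)-5-({[tert-butyl(dimethyl)silyl]oxy}methyl)-8-hydroxyocta-1,5-dien-3-yl (2S)-2-methylbutanoate | OCC/C=C(/CO[Si](C)(C)C(C)(C)C)C[C@H](OC(=O)[C@@H](C)CC)C=C | intermediate
16 | (3S,5E)-5-({[tert-butyl(dimethyl)silyl]oxy}methyl)-8-iodoocta-1,5-dien-3-yl (2S)-2-methylbutanoate | ICC/C=C(/CO[Si](C)(C)C(C)(C)C)C[C@H](OC(=O)[C@@H](C)CC)C=C | intermediate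
17 | [(3E,6S)-4-({[tert-butyl(dimethyl)silyl]oxy}methyl)-6-{[(2S)-2-methylbutanoyl]oxy}octa-3,7-dien-1-yl]zinc iodide | I[Zn]CC/C=C(/CO[Si](C)(C)C(C)(C)C)C[C@H](OC(=O)[C@@H](C)CC)C=C | intermediate (not isolated)
18 | (3S,5E,9E)-9-(acetoxymethyl)-5-({[tert-butyl(dimethyl)silyl]oxy}methyl)-11-oxoundeca-1,5,9-trien-3-yl (2S)-2-methylbutanoate | O=C/C=C(/COC(C)=O)CC/C=C(/CO[Si](C)(C)C(C)(C)C)C[C@H](OC(=O)[C@@H](C)CC)C=C | intermediate
19 | 2-methylidenepropane-1,3-diol | C=C(CO)CO | starting material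
20 | 2-({[tert-butyl(dimethyl)silyl]oxy}methyl)prop-2-en-1-ol | C=C(CO)CO[Si](C)(C)C(C)(C)C | intermediate
21 | 2-({[tert-butyl(dimethyl)silyl]oxy}methyl)prop-2-en-1-yl methanesulfonate | C=C(COS(C)(=O)=O)CO[Si](C)(C)C(C)(C)C | intermediate (not isolated)
22 | {[2-(bromomethyl)prop-2-en-1-yl]oxy}(tert-butyl)dimethylsilane | C=C(CBr)CO[Si](C)(C)C(C)(C)C | intermediate
23 | (4S,6E,10E)-10-(acetoxymethyl)-1-bromo-2,6-bis({[tert-butyl(dimethyl)silyl]oxy}methyl)-12-oxododeca-2,6,10-trien-4-yl (2S)-2-methylbutanoate, 2E/2Z mixture (geometry at that bond left open in the SMILES) | O=C/C=C(/COC(C)=O)CC/C=C(/CO[Si](C)(C)C(C)(C)C)C[C@H](OC(=O)[C@@H](C)CC)C=C(CBr)CO[Si](C)(C)C(C)(C)C | intermediate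
24 | allylchromium dichloride derived from 23 (CrCl2 unit on the former CH2Br carbon) | O=C/C=C(/COC(C)=O)CC/C=C(/CO[Si](C)(C)C(C)(C)C)C[C@H](OC(=O)[C@@H](C)CC)C=C(C[Cr](Cl)Cl)CO[Si](C)(C)C(C)(C)C | intermediate (not isolated)
25 | (1(10)E,4E,6R,7S,8S)-15-acetoxy-12,14-bis{[tert-butyl(dimethyl)silyl]oxy}-6-hydroxygermacra-1(10),4,11(13)-trien-8-yl (2S)-2-methylbutanoate (ten-membered carbocycle) | C=C(CO[Si](C)(C)C(C)(C)C)[C@H]1[C@H](O)/C=C(/COC(C)=O)CC/C=C(/CO[Si](C)(C)C(C)(C)C)C[C@@H]1OC(=O)[C@@H](C)CC | intermediate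
26 | (1(10)E,4E,6R,7S,8S)-15-acetoxy-6,12,14-trihydroxygermacra-1(10),4,11(13)-trien-8-yl (2S)-2-methylbutanoate | C=C(CO)[C@H]1[C@H](O)/C=C(/COC(C)=O)CC/C=C(/CO)C[C@@H]1OC(=O)[C@@H](C)CC | intermediate
27 | (6R,7R,8S)-15-acetoxy-12-hydroxy-14-oxo-6,12-epoxygermacra-1(10),4,11(13)-trien-8-yl (2S)-2-methylbutanoate (lactol, both C12 epimers) | C=C1C(O)O[C@@H]2/C=C(/COC(C)=O)CC/C=C(/C=O)C[C@H](OC(=O)[C@@H](C)CC)[C@@H]12 | intermediate (not isolated)
28 | [(3aR,4S,6E,10E,11aR)-10-(acetoxymethyl)-6-formyl-3-methylidene-2-oxo-2,3,3a,4,5,8,9,11a-octahydrocyclodeca[b]furan-4-yl] (2S)-2-methylbutanoate | C=C1C(=O)O[C@@H]2/C=C(/COC(C)=O)CC/C=C(/C=O)C[C@H](OC(=O)[C@@H](C)CC)[C@@H]12 | target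

**Step count and risks**

Total steps: 18. Longest linear sequence: 12 (steps 5–12 and 15–18, from 7).

Most likely to fail, step 16 (macrocyclic allylation). The risks are ring strain and oligomerisation, loss of the C8 acyloxy group by 1,4-elimination from the allylchromium, and erosion of the anti/Felkin selectivity in the ring-forming transition state. Fallback: set the three stereocentres intermolecularly and close the ring at C3–C4 instead. It sets out from 16 (with 22 and 4) and comes back at 26. Cross-metathesis of 16 with 22 gives bromo iodide F1. CrCl2 in THF converts only its allylic bromide into the allylchromium, which adds to the aldehyde of 4 to give homoallylic alcohol F2 (the alkyl and vinyl iodides are inert without a nickel co-catalyst). TESOTf and 2,6-lutidine give triethylsilyl ether F3. Zn/LiCl inserts into the primary C–I bond to give alkylzinc iodide F4, and Pd(PPh3)4 at high dilution closes the ten-membered ring by intramolecular Negishi coupling to macrocyclic silyl ether F5. HF·pyridine then removes all three silyl groups to give 26.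

Second, step 15 (cross-metathesis). A hindered allylic-ester alkene must couple with a 1,1-disubstituted allylic bromide, so conversion may be low. Fallback: make the C7=C11 bond intramolecularly through a temporary silicon tether. It sets out from 12 (with 20) and comes back at 23 as the single isomer with CH2Br cis to C8. Treating 12 with Ph2SiCl2/Et3N and then 20 gives mixed silaketal F6. Ring-closing metathesis (second-generation Grubbs catalyst, CH2Cl2, 40 °C) gives cyclic silaketal F7. K2CO3 in MeOH releases diol F8. TESCl/imidazole at −40 °C caps the primary hydroxyl to give triethylsilyl ether F9. 13 with DCC/DMAP gives ester F10. DDQ gives alcohol F11, and I2/PPh3/imidazole gives iodide F12. Zn/LiCl gives alkylzinc iodide F13, which couples with 4 under Pd(PPh3)4 to give enal F14. AcOH/THF/H2O at 0 °C removes only the triethylsilyl group to give allylic alcohol F15, and PBr3/pyridine in Et2O at −20 °C gives 23.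

Third, step 5 (epoxide opening/lactonisation). Attack at the allylic carbon or in the SN2′ sense, and phosphoryl transfer leading to a cyclopropane instead of the lactone, can cut the yield. Fallback: build the lactone with malonate and add phosphorus afterwards. It sets out from 7 and comes back at 9. Diethyl malonate with NaOEt in EtOH opens 7 at the CH2 terminus and lactonises to ester lactone F16. LiCl in wet DMSO at 150 °C (Krapcho dealkoxycarbonylation) gives vinyl lactone F17. LiN(iPr)2 and then ClP(O)(OEt)2 at −78 °C give enol phosphate F18, and a second equivalent of LiN(iPr)2 triggers the 1,3-shift of phosphorus from oxygen to carbon to give 9.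

**Further compounds**
F1 | step 16 | bromo iodide: (4S,6E)-1-bromo-2,6-bis({[tert-butyl(dimethyl)silyl]oxy}methyl)-9-iodonona-2,6-dien-4-yl (2S)-2-methylbutanoate, 2E/2Z mixture | ICC/C=C(/CO[Si](C)(C)C(C)(C)C)C[C@H](OC(=O)[C@@H](C)CC)C=C(CBr)CO[Si](C)(C)C(C)(C)C
F2 | step 16 | homoallylic alcohol: open-chain adduct of the allylchromium from F1 with 4 (C6–C8 configured as in 25, Z vinyl iodide at C4, primary iodide at C3) | C=C(CO[Si](C)(C)C(C)(C)C)[C@@H]([C@H](O)/C=C(/COC(C)=O)I)[C@@H](OC(=O)[C@@H](C)CC)C/C(CO[Si](C)(C)C(C)(C)C)=C\CCI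
F3 | step 16 | triethylsilyl ether of F2 at O6 | C=C(CO[Si](C)(C)C(C)(C)C)[C@@H]([C@H](O[Si](CC)(CC)CC)/C=C(/COC(C)=O)I)[C@@H](OC(=O)[C@@H](C)CC)C/C(CO[Si](C)(C)C(C)(C)C)=C\CCI
F4 | step 16 | alkylzinc iodide from F3 (zinc on C3) | C=C(CO[Si](C)(C)C(C)(C)C)[C@@H]([C@H](O[Si](CC)(CC)CC)/C=C(/COC(C)=O)I)[C@@H](OC(=O)[C@@H](C)CC)C/C(CO[Si](C)(C)C(C)(C)C)=C\CC[Zn]I
F5 | step 16 | macrocyclic silyl ether: 6-O-triethylsilyl ether of 25 | C=C(CO[Si](C)(C)C(C)(C)C)[C@H]1[C@H](O[Si](CC)(CC)CC)/C=C(/COC(C)=O)CC/C=C(/CO[Si](C)(C)C(C)(C)C)C[C@@H]1OC(=O)[C@@H](C)CC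
F6 | step 15 | mixed silaketal: diphenylsilyl bis-ether of 12 (at O8) and 20 | COc1ccc(COCC/C=C(/CO[Si](C)(C)C(C)(C)C)C[C@H](O[Si](c2ccccc2)(c2ccccc2)OCC(=C)CO[Si](C)(C)C(C)(C)C)C=C)cc1
F7 | step 15 | cyclic silaketal: 2,2-diphenyl-4,7-dihydro-1,3,2-dioxasilepine carrying CH2OTBS at C5 and the C8 side chain at C7 | COc1ccc(COCC/C=C(/CO[Si](C)(C)C(C)(C)C)C[C@@H]2O[Si](c3ccccc3)(c3ccccc3)OCC(CO[Si](C)(C)C(C)(C)C)=C2)cc1
F8 | step 15 | diol: C8 secondary alcohol with free CH2OH cis to C8 on the C7=C11 alkene | COc1ccc(COCC/C=C(/CO[Si](C)(C)C(C)(C)C)C[C@H](O)/C=C(\CO)CO[Si](C)(C)C(C)(C)C)cc1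
F9 | step 15 | triethylsilyl ether of F8 at the primary hydroxyl | COc1ccc(COCC/C=C(/CO[Si](C)(C)C(C)(C)C)C[C@H](O)/C=C(\CO[Si](CC)(CC)CC)CO[Si](C)(C)C(C)(C)C)cc1
F10 | step 15 | ester: (2S)-2-methylbutanoate of F9 at O8 | COc1ccc(COCC/C=C(/CO[Si](C)(C)C(C)(C)C)C[C@H](OC(=O)[C@@H](C)CC)/C=C(\CO[Si](CC)(CC)CC)CO[Si](C)(C)C(C)(C)C)cc1
F11 | step 15 | alcohol: F10 without the PMB group | OCC/C=C(/CO[Si](C)(C)C(C)(C)C)C[C@H](OC(=O)[C@@H](C)CC)/C=C(\CO[Si](CC)(CC)CC)CO[Si](C)(C)C(C)(C)C
F12 | step 15 | iodide from F11 | ICC/C=C(/CO[Si](C)(C)C(C)(C)C)C[C@H](OC(=O)[C@@H](C)CC)/C=C(\CO[Si](CC)(CC)CC)CO[Si](C)(C)C(C)(C)C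
F13 | step 15 | alkylzinc iodide from F12 | I[Zn]CC/C=C(/CO[Si](C)(C)C(C)(C)C)C[C@H](OC(=O)[C@@H](C)CC)/C=C(\CO[Si](CC)(CC)CC)CO[Si](C)(C)C(C)(C)C
F14 | step 15 | enal: Negishi product of F13 and 4 | O=C/C=C(/COC(C)=O)CC/C=C(/CO[Si](C)(C)C(C)(C)C)C[C@H](OC(=O)[C@@H](C)CC)/C=C(\CO[Si](CC)(CC)CC)CO[Si](C)(C)C(C)(C)C
F15 | step 15 | allylic alcohol: F14 without the triethylsilyl group | O=C/C=C(/COC(C)=O)CC/C=C(/CO[Si](C)(C)C(C)(C)C)C[C@H](OC(=O)[C@@H](C)CC)/C=C(\CO)CO[Si](C)(C)C(C)(C)C
F16 | step 5 | ester lactone: ethyl (5S)-5-ethenyl-2-oxooxolane-3-carboxylate | C=C[C@H]1OC(=O)C(C(=O)OCC)C1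
F17 | step 5 | vinyl lactone: (5S)-5-ethenyloxolan-2-one | C=C[C@H]1OC(=O)CC1
F18 | step 5 | enol phosphate: diethyl (5S)-5-ethenyl-4,5-dihydrofuran-2-yl phosphate | C=C[C@H]1OC(OP(=O)(OCC)OCC)=CC1
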